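electrophile 0.80 M; protonated nucleophile 2.00 M; time 2.5 h

- the concentration of free base at which the part of the electrophile that has reacted at 2.5 h is just 50%, in M

- target is meant together with its idle adduct B
- acid set free is meant together with its idle adduct A
- the amount of free base is what is sought; it is there from the start
- what has gone from electrophile into another species counts as reacted, even if it can come back
- run time (flask): 2.5 h

    electrophile + nucleophile → acid set free + target (k1 = 0.00872 M⁻¹ min⁻¹)
    nucleophile + acid set free ⇌ protonated nucleophile, settled at all times (K2 = 170 M⁻¹)
    acid set free + free base ⇌ salt of the base, settled at all times (K3 = 222 M⁻¹)
    electrophile + acid set free ⇌ idle adduct A, settled at all times (K4 = 2.9 M⁻¹)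
    nucleophile + target ⇌ idle adduct B, settled at all times (K5 = 10 M⁻¹)
    electrophile → decomposition product (k6 = 1.66 × 10⁻⁵ min⁻¹)

1. At early times nothing had turned over, so I took the free nucleophile, N, as what the free base frees from the protonated nucleophile. The constant of that exchange is the salt constant over the protonation constant, 1.31.
2. I went to logarithms. With k the rate constant of the step from electrophile and nucleophile, the logarithm of the electrophile falls by k·N per unit time. To lose a factor of two in 2.5 h, N had to average 0.530 M. I called this the needed nucleophile: the level at which the half-life of the electrophile by that step equals the run time.
3. Low extreme: suppose turnover costs no nucleophile. Holding N at the needed level then takes a charge of free base of 0.676 M.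
4. High extreme: suppose N is still at the needed level at the end, with extent x = 0.400 M. Each turnover uses one nucleophile, and its acid protonates another. At that N, 84.1% of the target sits in idle adduct B, holding a further nucleophile. The charge becomes 2.59 M.
5. N falls along the run, so I set it to the needed level at the middle of the logarithmic drop, where the electrophile is down by the square root of two and x = 0.234 M. That gave 1.66 M. I left out idle adduct A, and also decomposition, whose half-life of 29 d is far longer than the run.
6. The forecast gave 1.55 M, lower than my figure, from a trial charge integrated along the extent of the main step: “Simpson's rule gives an integral of about 1.36, slightly too large.”
7. The simulation gave 1.55 M.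

In that flask the half-life of the electrophile by the main step was 2.3 h at 0.708 h and 4.5 h at 2.50 h, shorter and then longer than the run, which reads as N of 0.585 M and then 0.294 M on either side of the needed 0.530 M. For the thin run, at twice the dilution, I put N at 0.265 M, which reckoned to 29.3% reacted, and that run gave 36.6%.

The numbers of this flask were drawn at random within sensible limits; the flask was simulated.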